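The data are simulated for substances that don't exist; noise was put on by code.

**The question.** How strongly did the rate of making left-handed product in the flask answer to the partner charged, at 10 % conversion?

| flask | left-handed substrate | right-handed substrate | partner | free catalyst | remark |
|---|---|---|---|---|---|
| noon | 0.30 M | 0.30 M | 0.23 M | 1.5 mM | run made earlier |
| dusk | 0.30 M | 0.30 M | 0.34 M | 1.5 mM | run made earlier |
| flask | 0.30 M | 0.30 M | 0.450 M | 1.5 mM |  |

| run | time / min | left-handed product / % | left-handed substrate / % |
|---|---|---|---|
| noon | 10.0 | 0 | 47.1 |
| noon | 20.0 | 3.6 | 48.4 |
| noon | 50.0 | 5.4 | 44.6 |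
| noon | 120 | 9.8 | 39.1 |
| dusk | 30.0 | 4.5 | 47.2 |
| dusk | 60.0 | 8.4 | 41.3 |
| dusk | 90.0 | 11.0 | 37.6 |
| dusk | 120 | 13.1 | 34.3 |

(standard deviation of a reading: 1 percentage point)

- apparent order in partner when 10 % of the left-handed substrate and right-handed substrate together are converted (percent change of the rate of making left-handed product for one percent more partner charged)
- factor on the rate of making left-handed product when 10 % of the left-handed substrate and right-handed substrate together are converted if partner is charged twice over

- free catalyst is single-handed; left-handed substrate and right-handed substrate are mirror images of each other, charged as a racemate, each of them at the stated concentration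

**The rule.** I worked with the partner left. I took the conversion as left-handed product, 0.0600 M, and called the partner lost per product made the cost. If the rate is proportional to c(partner) and the cost is steady, the fraction of partner left is f = 1 − cost × c(product) / charge. The order is then 1/f and the doubling factor 1 + 1/f.

**Crude bracket.** A cost of one gives a floor of 1.15. The dusk run made 13.1 % from its charge, so its cost was at most 4.33, which gives a roof of 2.36.

**Tighter bracket.** The dusk run gained 8.4 % up to 60.0 min, then 4.7 percentage points over the same span again. I extrapolated that falling rate to zero, which put the dusk ceiling at 19.1 % and the cost at 2.97. Dividing the rates first by the mean left-handed substrate, as for a first-order dependence, gave 24.4 % and 2.32. These are readings with a scatter of 1 point, not walls. I carried the midpoint, 2.65, as the cost. For the flask the order lay between 1.45 and 1.66, the factor between 2.45 and 2.66.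

**The forecast.** It gave 1.05 and 2, both lower than my lower limits, and it took a cost of one: “Assuming 1:1 stoichiometry”.

**The result.** The flask gave an order of 1.5 and a factor of 2.45.

    partner → decomposed reagent (k = 0.350 h⁻¹)
    free catalyst + left-handed substrate ⇌ catalyst intermediate A (K = 69.0 M⁻¹, k = 18000 M⁻¹ h⁻¹)
    partner + catalyst intermediate B → free catalyst + right-handed product (k = 4.00 M⁻¹ h⁻¹)
    partner + catalyst intermediate A → free catalyst + left-handed product (k = 160 M⁻¹ h⁻¹)
    free catalyst + right-handed substrate ⇌ catalyst intermediate B (K = 4.20 M⁻¹, k = 4300 M⁻¹ h⁻¹)

**The cost.** At 1.25 h the flask held decomposed reagent 0.142 M beside left-handed product 14.0 %, a cost of 2.68. At my cost of 2.65, the flask's charge buys 28.3 % of the substrates together as left-handed product; at 25.0 h, with partner, the limiting reagent, at 0 %, the flask held 27.6 %.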